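The disconnection is the C7–C8 bond. The vicinal oxygen pair on C7 and C8, which ties ring A (the 3-hydroxy-4,5-dimethoxyphenyl ring) to the C9 methyl group, is an acyloin in disguise, so a ring A aldehyde and acetaldehyde are its two halves. A thiamine diphosphate-dependent carboligase joins them in one operation, forming C7–C8 and fixing C8 as the (S)-carbinol without closing a ring. The precursor is 3-hydroxy-4,5-dimethoxybenzaldehyde masked as its small allyl ether, which later leaves under neutral zerovalent-palladium catalysis, so the ionisable C7 benzylic alcohol never meets acid. Mitsunobu inversion by the ring B phenol and Felkin–Anh reduction then deliver the (7R,8R) ether.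

Key step: step 2

Remark: C7 is the benzylic carbon on ring A, C8 the carbon carrying the ring B oxygen, C9 the methyl carbon; it is assumed that a benzoylformate decarboxylase (wild type or a known active-site variant) turning over the 3,4,5-trioxygenated aldehyde is found by screening; step 2 is a pure addition and forms no co-product.

Step 1
Reactants: 1 3-hydroxy-4,5-dimethoxybenzaldehyde
Product: 2 3-(allyloxy)-4,5-dimethoxybenzaldehyde
Conditions: allyl bromide, K2CO3, DMF, rt
Reagents that add atoms: allyl bromide, C=CCBr
Why: Williamson ether synthesis, in which the phenoxide formed by K2CO3 displaces bromide from the primary allylic halide (SN2) while the aldehyde is inert; no stereocentre is formed.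

Step 2
Reactants: 2 3-(allyloxy)-4,5-dimethoxybenzaldehyde; 3 acetaldehyde
Product: 4 (S)-1-[3-(allyloxy)-4,5-dimethoxyphenyl]-2-hydroxypropan-1-one
Conditions: benzoylformate decarboxylase (Pseudomonas putida; wild type or H281A/L476Q variant), thiamine diphosphate, MgSO4, KH2PO4/K2HPO4 buffer pH 7.0, DMSO (20% v/v), excess 3, 30 °C
Reagents that add atoms: none
Why: The thiazolium ylide of the enzyme-bound cofactor adds to the aldehyde carbon of 2, and deprotonation gives the enamine-type acyl anion equivalent, which attacks the carbonyl carbon of acetaldehyde to form C7–C8 before the cofactor is expelled and the C7 ketone appears. The closest known reaction type is the benzoylformate decarboxylase-catalysed cross-acyloin condensation of substituted benzaldehydes with acetaldehyde to (S)-2-hydroxy-1-arylpropan-1-ones. No ring is closed. The one new stereocentre, C8, is controlled by the protein: acetaldehyde can only bind with its methyl group in the small pocket beside the cofactor, so one face of the acceptor carbonyl is presented and the (S)-carbinol should result. The step needs chemoselectivity (aryl aldehyde as donor, acetaldehyde as acceptor, no benzoin or acetoin), which is secured by a donor site shaped for an aroyl group, by the excess of the small acceptor and by the meta position of the allyloxy group, a position this enzyme family tolerates; the para methoxy group is the feature that may call for a variant.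

Step 3
Reactants: 4 (S)-1-[3-(allyloxy)-4,5-dimethoxyphenyl]-2-hydroxypropan-1-one; 5 4-allyl-2,6-dimethoxyphenol
Product: 6 (R)-2-(4-allyl-2,6-dimethoxyphenoxy)-1-[3-(allyloxy)-4,5-dimethoxyphenyl]propan-1-one
Conditions: PPh3, DIAD, THF, 0 °C to rt
Reagents that add atoms: none
Why: Mitsunobu etherification, in which the C8 alkoxyphosphonium, made more SN2-reactive by the adjacent carbonyl, is displaced by the phenoxide of 5 with inversion to the (R)-aryl ether under near-neutral conditions that should leave the enolisable C8–H untouched.

Step 4
Reactants: 6 (R)-2-(4-allyl-2,6-dimethoxyphenoxy)-1-[3-(allyloxy)-4,5-dimethoxyphenyl]propan-1-one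
Product: 7 (1R,2R)-2-(4-allyl-2,6-dimethoxyphenoxy)-1-[3-(allyloxy)-4,5-dimethoxyphenyl]propan-1-ol
Conditions: LiBH(s-Bu)3, THF, −78 °C; then H2O
Reagents that add atoms: none
Why: Felkin–Anh (polar, non-chelated) ketone reduction, in which the bulky hydride approaches anti to the C8–OAr bond and past the C8–H, not the methyl group, which should give the (7R) carbinol and hence the threo (7R,8R) alcohol, hydride transfer at −78 °C being faster than enolisation at C8.

Step 5
Reactants: 7 (1R,2R)-2-(4-allyl-2,6-dimethoxyphenoxy)-1-[3-(allyloxy)-4,5-dimethoxyphenyl]propan-1-ol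
Product: 8 5-[(1R,2R)-2-(4-allyl-2,6-dimethoxyphenoxy)-1-hydroxypropyl]-2,3-dimethoxyphenol
Conditions: Pd(PPh3)4 (cat.), morpholine, THF, rt
Reagents that add atoms: none
Why: Tsuji–Trost-type deallylation, in which zerovalent palladium ionises only the aryl allyl ether (phenoxide as leaving group) to a π-allyl complex that morpholine captures, while the C-allyl group of ring B, the methyl ethers, the C8 aryl ether and the C7 benzylic alcohol are untouched under these neutral conditions, so both stereocentres are kept.

Compound list
1 | 3-hydroxy-4,5-dimethoxybenzaldehyde | O=Cc1cc(O)c(OC)c(OC)c1 | starting material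
2 | 3-(allyloxy)-4,5-dimethoxybenzaldehyde | O=Cc1cc(OCC=C)c(OC)c(OC)c1 | intermediate
3 | acetaldehyde | CC=O | starting material
4 | (S)-1-[3-(allyloxy)-4,5-dimethoxyphenyl]-2-hydroxypropan-1-one | C[C@H](O)C(=O)c1cc(OCC=C)c(OC)c(OC)c1 | intermediate
5 | 4-allyl-2,6-dimethoxyphenol | C=CCc1cc(OC)c(O)c(OC)c1 | starting material
6 | (R)-2-(4-allyl-2,6-dimethoxyphenoxy)-1-[3-(allyloxy)-4,5-dimethoxyphenyl]propan-1-one | C=CCc1cc(OC)c(O[C@H](C)C(=O)c2cc(OCC=C)c(OC)c(OC)c2)c(OC)c1 | intermediate
7 | (1R,2R)-2-(4-allyl-2,6-dimethoxyphenoxy)-1-[3-(allyloxy)-4,5-dimethoxyphenyl]propan-1-ol | C=CCc1cc(OC)c(O[C@H](C)[C@H](O)c2cc(OCC=C)c(OC)c(OC)c2)c(OC)c1 | intermediate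
8 | 5-[(1R,2R)-2-(4-allyl-2,6-dimethoxyphenoxy)-1-hydroxypropyl]-2,3-dimethoxyphenol | C=CCc1cc(OC)c(O[C@H](C)[C@H](O)c2cc(O)c(OC)c(OC)c2)c(OC)c1 | target

Total step count: 5. Longest linear sequence: 5 steps (1 → 2 → 4 → 6 → 7 → 8).

Steps most likely to fail

Step 2. The enzyme may turn over the para-oxygenated, trisubstituted donor only slowly, so that conversion stalls, or it may hold the acceptor less firmly, so that enantioselectivity erodes. The fallback sets out from 2 and comes back at 4, and replaces enzyme control by a chiral oxidant. Addition of EtMgBr (THF, 0 °C) should give racemic 1-[3-(allyloxy)-4,5-dimethoxyphenyl]propan-1-ol F1. Oxidation with MnO2 (CH2Cl2, rt) should give 1-[3-(allyloxy)-4,5-dimethoxyphenyl]propan-1-one F2. Davis asymmetric hydroxylation of its sodium enolate (NaN(SiMe3)2, (+)-(camphorsulfonyl)oxaziridine, THF, −78 °C) should then give ketol 4. The (+)-reagent is expected, by analogy with propiophenone, to give the (S)-ketol; its antipode is available if the sense proves opposite.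

Step 3. Displacement by the di-ortho-substituted phenol may be slow, letting elimination or alkylation of the hydrazide compete, and the activated ketol may lose C8 configuration by enolisation. The fallback sets out from 4 and comes back at 6, and separates activation from displacement. Mesylation (MsCl, Et3N, CH2Cl2, −20 °C) should give, with retention, (S)-1-[3-(allyloxy)-4,5-dimethoxyphenyl]-1-oxopropan-2-yl methanesulfonate F3. This α-keto sulfonate, a highly reactive SN2 electrophile, should be displaced with inversion by phenol 5 and K2CO3 in acetone at 0 °C to rt.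

Step 4. Facial selectivity may be poor if a lithium-chelated transition state (carbonyl and ether oxygens) competes with the Felkin–Anh one, and the basic hydride may epimerise C8 before it reduces. The fallback sets out from 6 and comes back at 7, and replaces substrate control by catalyst control. Noyori–Ikariya asymmetric transfer hydrogenation with RuCl(p-cymene)[(S,S)-TsDPEN] in HCO2H/Et3N (5:2) lets the chiral ruthenium hydride select the carbonyl face. By the usual aryl/alkyl recognition the (S,S) catalyst should give the (7R) carbinol, and it leaves the terminal alkenes alone. This fallback makes no new compound (F0).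

Further compounds
F1 | step 2 | 1-[3-(allyloxy)-4,5-dimethoxyphenyl]propan-1-ol (racemic) | CCC(O)c1cc(OCC=C)c(OC)c(OC)c1
F2 | step 2 | 1-[3-(allyloxy)-4,5-dimethoxyphenyl]propan-1-one | CCC(=O)c1cc(OCC=C)c(OC)c(OC)c1
F3 | step 3 | (S)-1-[3-(allyloxy)-4,5-dimethoxyphenyl]-1-oxopropan-2-yl methanesulfonate | C[C@H](OS(C)(=O)=O)C(=O)c1cc(OCC=C)c(OC)c(OC)c1
F0 | step 4 | none | none
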